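**Plan**
- Retrosynthetic cuts (side chain numbered C1'–C13' from C2): C5'–C6' (alkynylation of an allylic bromide), C4–C4a of pyran ring B (gold hydroarylation), C3'=C4' (Wittig) and O1–C8a (SNAr ether formation).
- Forward: geraniol is turned into (S)-3,7-dimethyloct-6-en-1-yn-3-ol, which is used twice. One portion is O-arylated; the para nitrile becomes the C6 oxygen and the prenyl end an E-enoate. Ring B is then closed, the ester becomes an allylic bromide, the second portion of the alkynol is attached, and trans-reduction and desilylation finish the route.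
- Enabling feature: in ring A (C4a, C5–C8, C8a) C8 carries a methyl group and C6 the oxygen, so an O1 aryl ether of the C2 carbinol has C4a as its only free ortho carbon. The ethynyl group on C2 supplies C3 and C4.
- Stereochemistry: one Sharpless epoxidation sets the carbinol carbon that serves as both C2 and C8'; its C–O bond is never broken afterwards. The E alkenes come from the Wittig reaction (C3'=C4') and the hydroxyl-directed trans-hydroalumination (C6'=C7').

Key step: step 10

Remark: the oxirane carbon created in step 6 forms without control and is carried as a mixture of both configurations, because step 8 turns it into the aldehyde carbon; the alkene geometry of the chloroalkene intermediate of step 3 is likewise immaterial.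

**Step 1**
Reactants: 1 geraniol
Product: 2 [(2S,3S)-3-methyl-3-(4-methylpent-3-en-1-yl)oxiran-2-yl]methanol ((2S,3S)-2,3-epoxygeraniol)
Conditions: Ti(OiPr)4 (5 mol%), L-(+)-diethyl tartrate (7 mol%), t-BuOOH, 4 Å MS, CH2Cl2, −20 °C
Reagents that add atoms: tert-butyl hydroperoxide, CC(C)(C)OO
Why: Sharpless asymmetric epoxidation, in which the titanium tartrate complex binds the allylic hydroxyl and with L-(+)-diethyl tartrate should deliver oxygen to the alkene face that gives the (2S,3S)-epoxide, while the remote C6=C7 alkene has no directing hydroxyl and stays untouched.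

**Step 2**
Reactants: 2 (2S,3S)-2,3-epoxygeraniol
Product: 3 (2S,3R)-3-(chloromethyl)-2-methyl-2-(4-methylpent-3-en-1-yl)oxirane
Conditions: PPh3, CCl4, NaHCO3, reflux
Reagents that add atoms: carbon tetrachloride, ClC(Cl)(Cl)Cl
Why: Appel chlorination replaces the primary hydroxyl by chloride under buffered, essentially neutral conditions, so the oxirane and both stereocentres are unaffected (the descriptor at the CH carbon changes only through the priority of CH2Cl).

**Step 3**
Reactants: 3 the epoxy chloride
Product: 5 (S)-3,7-dimethyloct-6-en-1-yn-3-ol, via lithium (3S)-1-chloro-3,7-dimethylocta-1,6-dien-3-olate 4 (not isolated)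
Conditions: LiN(iPr)2 (3.5 equiv), THF, −78 → −30 °C; then aq. NH4Cl
Reagents that add atoms: none
Why: Base-induced fragmentation of a 2,3-epoxy chloride, in which deprotonation next to chlorine opens the oxirane by beta-elimination to the chloroalkenyl alkoxide 4 and a second dehydrochlorination gives the alkyne; the tertiary C–O bond is never broken, so the (S) centre is retained.

**Step 4**
Reactants: 5 (S)-3,7-dimethyloct-6-en-1-yn-3-ol; 6 4-fluoro-3-methylbenzonitrile
Product: 7 4-{[(3S)-3,7-dimethyloct-6-en-1-yn-3-yl]oxy}-3-methylbenzonitrile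
Conditions: KN(SiMe3)2 (1.05 equiv), THF, 0 °C; then 6, THF/DMF, rt → 50 °C
Reagents that add atoms: none
Why: SNAr addition–elimination of the preformed potassium tertiary alkoxide at the fluorine-bearing carbon activated by the para nitrile, a reliable way to hindered tertiary alkyl aryl ethers that does not touch the carbinol carbon, whose quaternary nature also excludes alkyne–allene isomerisation.

**Step 5**
Reactants: 7 the aryloxy benzonitrile
Product: 9 4-{[(3S)-3,7-dimethyloct-6-en-1-yn-3-yl]oxy}-3-methylbenzaldehyde, via N-aluminated aldimine 8 (not isolated)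
Conditions: iBu2AlH (1.3 equiv), CH2Cl2, −78 °C; then 1 M HCl, 0 °C (brief)
Reagents that add atoms: water, O
Why: Partial reduction of a nitrile, in which iBu2AlH adds one hydride at low temperature and stops at the aluminated imine 8, which aqueous acid hydrolyses to the aldehyde while alkyne, alkene and aryl ether stay inert.

**Step 6**
Reactants: 9 the aryloxy benzaldehyde
Product: 11 4-{[(3S)-5-(3,3-dimethyloxiran-2-yl)-3-methylpent-1-yn-3-yl]oxy}-3-methylphenol (both oxirane epimers), via aryl formate epoxide 10 (not isolated)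
Conditions: mCPBA (2.5 equiv), NaHCO3, CH2Cl2, 0 °C → rt; aq. Na2SO3 wash; then K2CO3 (cat.), MeOH, 0 °C
Reagents that add atoms: 3-chloroperbenzoic acid, OOC(=O)c1cccc(Cl)c1
Why: Baeyer–Villiger (Dakin-type) oxidation in which the para-alkoxyaryl group should migrate in preference to hydrogen to give formate 10, while the same peracid epoxidises the electron-rich trisubstituted alkene (Prilezhaev reaction) and thereby masks the aldehyde of step 8; the terminal alkyne is inert and mild methanolysis frees the phenol.

**Step 7**
Reactants: 11 the phenol epoxide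
Product: 12 triisopropyl(4-{[(3S)-5-(3,3-dimethyloxiran-2-yl)-3-methylpent-1-yn-3-yl]oxy}-3-methylphenoxy)silane (both oxirane epimers)
Conditions: iPr3SiCl, imidazole, DMF, rt
Reagents that add atoms: triisopropylsilyl chloride, CC(C)[Si](Cl)(C(C)C)C(C)C
Why: Standard silylation of a phenol; the bulky triisopropylsilyl ether is chosen because it should survive periodic acid, the gold catalyst, hydride reagents and K2CO3 in DMF and be removed only by fluoride at the end.

**Step 8**
Reactants: 12 the silyl ether epoxide
Product: 13 (4S)-4-methyl-4-[2-methyl-4-(triisopropylsilyloxy)phenoxy]hex-5-ynal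
Conditions: H5IO6 (1.3 equiv), THF/Et2O, 0 °C
Reagents that add atoms: none
Why: Periodic acid cleavage of a trisubstituted epoxide (hydrolytic opening at the tertiary carbon, then glycol cleavage) should give the aldehyde, which keeps the oxirane oxygen, and acetone, without touching the alkyne or the fully etherified hydroquinone, and it removes the uncontrolled oxirane centre.

**Step 9**
Reactants: 13 the alkynyl aldehyde; 14 ethyl 2-(triphenylphosphoranylidene)propanoate
Product: 15 ethyl (2E,6S)-2,6-dimethyl-6-[2-methyl-4-(triisopropylsilyloxy)phenoxy]oct-2-en-7-ynoate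
Conditions: CH2Cl2, rt → 40 °C
Reagents that add atoms: none
Why: Wittig olefination with a stabilised ylide should give the (E)-trisubstituted enoate selectively, at a temperature far below the onset of a thermal propargyl Claisen rearrangement of the aryl ether.

**Step 10**
Reactants: 15 the aryl propargyl ether enoate
Product: 16 ethyl (2E)-5-[(2S)-2,8-dimethyl-6-(triisopropylsilyloxy)-2H-chromen-2-yl]-2-methylpent-2-enoate
Conditions: Ph3PAuNTf2 (3 mol%), CH2Cl2, 0 °C → rt
Reagents that add atoms: none
Why: Monovalent gold coordinates the terminal alkyne, arene carbon C4a attacks the alkyne terminus anti to the metal, the Wheland intermediate rearomatises and protodeauration releases the C3=C4 alkene and the catalyst. The closest known reaction is the Ph3PAuNTf2-catalysed intramolecular hydroarylation of aryl propargyl ethers, 1,1-disubstituted ones included, to 2H-chromenes. Pyran ring B closes in the 6-endo-dig mode with formation of the C4–C4a bond. No stereocentre is created, and C2 keeps its (S) configuration because the O1–C2 bond stays intact, unlike in the thermal Claisen pathway, where C2 becomes trigonal before ring closure. The step needs arene rather than alkene attack, endo rather than 5-exo closure and a single arylation site: the conjugated ester makes the chain alkene too electron-poor for 1,6-enyne cycloisomerisation, the unsubstituted alkyne terminus favours endo attack, and the C8 methyl and C6 silyloxy groups leave C4a as the only free position ortho to O1. Low temperature and the weakly coordinating counter-ion should keep ionisation of the tertiary propargylic C–O bond from competing.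

**Step 11**
Reactants: 16 the chromene ester
Product: 17 (2E)-5-[(2S)-2,8-dimethyl-6-(triisopropylsilyloxy)-2H-chromen-2-yl]-2-methylpent-2-en-1-ol
Conditions: iBu2AlH (2.5 equiv), CH2Cl2, −78 °C; then aq. potassium sodium tartrate (KNaC4H4O6)
Reagents that add atoms: none
Why: 1,2-Reduction of a conjugated ester by iBu2AlH should give the (E)-allylic alcohol without touching the chromene alkene or the aryl silyl ether.

**Step 12**
Reactants: 17 the allylic alcohol
Product: 18 {[(2S)-2-[(3E)-5-bromo-4-methylpent-3-en-1-yl]-2,8-dimethyl-2H-chromen-6-yl]oxy}triisopropylsilane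
Conditions: CBr4, PPh3, CH2Cl2, 0 °C
Reagents that add atoms: carbon tetrabromide, BrC(Br)(Br)Br
Why: Appel bromination converts the primary allylic alcohol into the bromide by SN2 displacement of the oxyphosphonium group under neutral conditions, which should preserve the E geometry.

**Step 13**
Reactants: 18 the allylic bromide; 5 (S)-3,7-dimethyloct-6-en-1-yn-3-ol (1.5 equiv)
Product: 19 (6S,10E)-13-[(2S)-2,8-dimethyl-6-(triisopropylsilyloxy)-2H-chromen-2-yl]-2,6,10-trimethyltrideca-2,10-dien-7-yn-6-ol
Conditions: CuI (10 mol%), K2CO3 (1.5 equiv), Bu4NBr (10 mol%), DMF, rt, degassed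
Reagents that add atoms: none
Why: Copper-catalysed alkynylation of an allylic halide, in which the copper acetylide formed with CuI and K2CO3 should displace the primary bromide at its unhindered alpha carbon (SN2, not SN2') with retention of alkene geometry, the free tertiary hydroxyl being tolerated by the carbonate base.

**Step 14**
Reactants: 19 the skipped enynol
Product: 20 (6S,7E,10E)-13-[(2S)-2,8-dimethyl-6-(triisopropylsilyloxy)-2H-chromen-2-yl]-2,6,10-trimethyltrideca-2,7,10-trien-6-ol
Conditions: NaAlH2(OCH2CH2OCH3)2 (3 equiv), THF, 0 °C → rt; then aq. potassium sodium tartrate (KNaC4H4O6)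
Reagents that add atoms: none
Why: Hydroxyl-directed trans-hydroalumination of a propargylic alcohol by the alkoxide-bound aluminium hydride, followed by protonolysis on work-up, should give only the (E)-allylic alcohol, since the other alkenes lack a directing group and remain unreduced.

**Step 15**
Reactants: 20 the silyl-protected trienol
Product: 21 (2S)-2-[(3E,6E,8S)-8-hydroxy-4,8,12-trimethyltrideca-3,6,11-trien-1-yl]-2,8-dimethyl-2H-chromen-6-ol (CNP0155965.1)
Conditions: Bu4NF (1.1 equiv), THF, 0 °C; then aq. NH4Cl, degassed solvents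
Reagents that add atoms: none
Why: Fluoride-induced cleavage of the aryl silyl ether, driven by the strength of the Si–F bond, frees the phenol under conditions that should not harm the tertiary allylic alcohol or the chromene.

**Compound list**
1 | geraniol | CC(C)=CCC/C(C)=C/CO | starting material
2 | [(2S,3S)-3-methyl-3-(4-methylpent-3-en-1-yl)oxiran-2-yl]methanol | CC(C)=CCC[C@]1(C)O[C@H]1CO | intermediate
3 | (2S,3R)-3-(chloromethyl)-2-methyl-2-(4-methylpent-3-en-1-yl)oxirane | CC(C)=CCC[C@]1(C)O[C@H]1CCl | intermediate
4 | lithium (3S)-1-chloro-3,7-dimethylocta-1,6-dien-3-olate (C1=C2 geometry not defined) | [Li+].CC(C)=CCC[C@](C)([O-])C=CCl | intermediate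
5 | (S)-3,7-dimethyloct-6-en-1-yn-3-ol | CC(C)=CCC[C@](C)(O)C#C | intermediate
6 | 4-fluoro-3-methylbenzonitrile | Cc1cc(C#N)ccc1F | starting material
7 | 4-{[(3S)-3,7-dimethyloct-6-en-1-yn-3-yl]oxy}-3-methylbenzonitrile | C#C[C@](C)(CCC=C(C)C)Oc1ccc(C#N)cc1C | intermediate
8 | N-(diisobutylalumanyl)-1-(4-{[(3S)-3,7-dimethyloct-6-en-1-yn-3-yl]oxy}-3-methylphenyl)methanimine | C#C[C@](C)(CCC=C(C)C)Oc1ccc(C=N[Al](CC(C)C)CC(C)C)cc1C | intermediate
9 | 4-{[(3S)-3,7-dimethyloct-6-en-1-yn-3-yl]oxy}-3-methylbenzaldehyde | C#C[C@](C)(CCC=C(C)C)Oc1ccc(C=O)cc1C | intermediate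
10 | 4-{[(3S)-5-(3,3-dimethyloxiran-2-yl)-3-methylpent-1-yn-3-yl]oxy}-3-methylphenyl formate (both oxirane epimers) | C#C[C@](C)(CCC1OC1(C)C)Oc1ccc(OC=O)cc1C | intermediate
11 | 4-{[(3S)-5-(3,3-dimethyloxiran-2-yl)-3-methylpent-1-yn-3-yl]oxy}-3-methylphenol (both oxirane epimers) | C#C[C@](C)(CCC1OC1(C)C)Oc1ccc(O)cc1C | intermediate
12 | triisopropyl(4-{[(3S)-5-(3,3-dimethyloxiran-2-yl)-3-methylpent-1-yn-3-yl]oxy}-3-methylphenoxy)silane (both oxirane epimers) | C#C[C@](C)(CCC1OC1(C)C)Oc1ccc(O[Si](C(C)C)(C(C)C)C(C)C)cc1C | intermediate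
13 | (4S)-4-methyl-4-[2-methyl-4-(triisopropylsilyloxy)phenoxy]hex-5-ynal | C#C[C@](C)(CCC=O)Oc1ccc(O[Si](C(C)C)(C(C)C)C(C)C)cc1C | intermediate
14 | ethyl 2-(triphenylphosphoranylidene)propanoate | CCOC(=O)C(C)=P(c1ccccc1)(c1ccccc1)c1ccccc1 | starting material
15 | ethyl (2E,6S)-2,6-dimethyl-6-[2-methyl-4-(triisopropylsilyloxy)phenoxy]oct-2-en-7-ynoate | C#C[C@](C)(CC/C=C(\C)C(=O)OCC)Oc1ccc(O[Si](C(C)C)(C(C)C)C(C)C)cc1C | intermediate
16 | ethyl (2E)-5-[(2S)-2,8-dimethyl-6-(triisopropylsilyloxy)-2H-chromen-2-yl]-2-methylpent-2-enoate | CCOC(=O)/C(C)=C/CC[C@@]1(C)C=Cc2cc(O[Si](C(C)C)(C(C)C)C(C)C)cc(C)c2O1 | intermediate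
17 | (2E)-5-[(2S)-2,8-dimethyl-6-(triisopropylsilyloxy)-2H-chromen-2-yl]-2-methylpent-2-en-1-ol | OC/C(C)=C/CC[C@@]1(C)C=Cc2cc(O[Si](C(C)C)(C(C)C)C(C)C)cc(C)c2O1 | intermediate
18 | {[(2S)-2-[(3E)-5-bromo-4-methylpent-3-en-1-yl]-2,8-dimethyl-2H-chromen-6-yl]oxy}triisopropylsilane | BrC/C(C)=C/CC[C@@]1(C)C=Cc2cc(O[Si](C(C)C)(C(C)C)C(C)C)cc(C)c2O1 | intermediate
19 | (6S,10E)-13-[(2S)-2,8-dimethyl-6-(triisopropylsilyloxy)-2H-chromen-2-yl]-2,6,10-trimethyltrideca-2,10-dien-7-yn-6-ol | CC(C)=CCC[C@](C)(O)C#CC/C(C)=C/CC[C@@]1(C)C=Cc2cc(O[Si](C(C)C)(C(C)C)C(C)C)cc(C)c2O1 | intermediate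
20 | (6S,7E,10E)-13-[(2S)-2,8-dimethyl-6-(triisopropylsilyloxy)-2H-chromen-2-yl]-2,6,10-trimethyltrideca-2,7,10-trien-6-ol | CC(C)=CCC[C@](C)(O)/C=C/C/C(C)=C/CC[C@@]1(C)C=Cc2cc(O[Si](C(C)C)(C(C)C)C(C)C)cc(C)c2O1 | intermediate
21 | (2S)-2-[(3E,6E,8S)-8-hydroxy-4,8,12-trimethyltrideca-3,6,11-trien-1-yl]-2,8-dimethyl-2H-chromen-6-ol | CC(C)=CCC[C@](C)(O)/C=C/C/C(C)=C/CC[C@@]1(C)C=Cc2cc(O)cc(C)c2O1 | target

**Totals**
Total step count: 15. Longest linear sequence: 15 steps (geraniol 1 to target 21); alkynol 5 from step 3 is used again in step 13, so no separate branch has to be built.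

**Steps most likely to fail**

Step 6. In the Criegee intermediate hydride may migrate instead of the aryl group, because the bulky tertiary alkoxy group is twisted out of conjugation by the neighbouring methyl group; this would lead to the benzoic acid and not to the formate. Fallback, from nitrile 7 back to phenol 11:
- Addition of MeMgBr (2.5 equiv, THF, reflux; the first equivalent is consumed by the alkyne C–H) and acidic hydrolysis of the ketimine should give the methyl ketone 1-(4-{[(3S)-3,7-dimethyloct-6-en-1-yn-3-yl]oxy}-3-methylphenyl)ethan-1-one F1.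
- In this ketone only aryl competes with methyl, so Baeyer–Villiger oxidation with buffered mCPBA (CH2Cl2, 40 °C, excess) should give, with concurrent epoxidation, 4-{[(3S)-5-(3,3-dimethyloxiran-2-yl)-3-methylpent-1-yn-3-yl]oxy}-3-methylphenyl acetate F2.
- Methanolysis with K2CO3 in MeOH returns to the route at 11.

Step 10. The cationic gold complex may ionise the tertiary propargylic C–O bond (erosion of enantiomeric purity, loss of the phenol), or closure may go 5-exo or through the chain alkene. Fallback, from 15 back to 16: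
- Electrophilic iodocyclisation with bis(pyridine)iodonium tetrafluoroborate and HBF4 in CH2Cl2 at −60 °C activates the alkyne as an iodonium ion. Anti attack of C4a should close ring B 6-endo, again without touching the O1–C2 bond, and give ethyl (2E)-5-[(2S)-3-iodo-2,8-dimethyl-6-(triisopropylsilyloxy)-2H-chromen-2-yl]-2-methylpent-2-enoate F3.
- Hydrogenolysis of the alkenyl iodide with Pd(OAc)2, PPh3, HCO2H and Et3N in DMF at 60 °C (zerovalent palladium formed in the flask) returns to the route at 16.

Step 4. The addition–elimination may be slow at a fluorine-bearing carbon flanked by the ortho methyl group when the nucleophile is a bulky tertiary alkoxide, which leaves room for alkyne deprotonation or attack at the nitrile. Fallback, from alkynol 5 back to aldehyde 13, bypassing steps 5 to 8 because the C6 oxygen is already present: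
- 4-Iodo-3-methylphenol is silylated (iPr3SiCl, imidazole, DMF) to triisopropyl(4-iodo-3-methylphenoxy)silane F4.
- Oxidation with mCPBA and TsOH in MeCN, then addition of 1,3,5-trimethoxybenzene, should give [2-methyl-4-(triisopropylsilyloxy)phenyl](2,4,6-trimethoxyphenyl)iodonium tosylate F5.
- The potassium alkoxide of 5 (KN(SiMe3)2, toluene, 0 °C → rt) is arylated by ligand coupling at trivalent iodine, which the ortho methyl group assists while trimethoxyphenyl stays on iodine, to give triisopropyl(4-{[(3S)-3,7-dimethyloct-6-en-1-yn-3-yl]oxy}-3-methylphenoxy)silane F6.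
- Lemieux–Johnson cleavage of the trisubstituted alkene (OsO4 cat., NaIO4, 2,6-lutidine, dioxane/H2O) returns to the route at 13.

**Further compounds**
F1 | step 6 | 1-(4-{[(3S)-3,7-dimethyloct-6-en-1-yn-3-yl]oxy}-3-methylphenyl)ethan-1-one | C#C[C@](C)(CCC=C(C)C)Oc1ccc(C(C)=O)cc1C
F2 | step 6 | 4-{[(3S)-5-(3,3-dimethyloxiran-2-yl)-3-methylpent-1-yn-3-yl]oxy}-3-methylphenyl acetate (both oxirane epimers) | C#C[C@](C)(CCC1OC1(C)C)Oc1ccc(OC(C)=O)cc1C
F3 | step 10 | ethyl (2E)-5-[(2S)-3-iodo-2,8-dimethyl-6-(triisopropylsilyloxy)-2H-chromen-2-yl]-2-methylpent-2-enoate | CCOC(=O)/C(C)=C/CC[C@@]1(C)C(I)=Cc2cc(O[Si](C(C)C)(C(C)C)C(C)C)cc(C)c2O1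
F4 | step 4 | triisopropyl(4-iodo-3-methylphenoxy)silane | Cc1cc(O[Si](C(C)C)(C(C)C)C(C)C)ccc1I
F5 | step 4 | [2-methyl-4-(triisopropylsilyloxy)phenyl](2,4,6-trimethoxyphenyl)iodonium tosylate | COc1cc(OC)c([I+]c2ccc(O[Si](C(C)C)(C(C)C)C(C)C)cc2C)c(OC)c1.Cc1ccc(S(=O)(=O)[O-])cc1
F6 | step 4 | triisopropyl(4-{[(3S)-3,7-dimethyloct-6-en-1-yn-3-yl]oxy}-3-methylphenoxy)silane | C#C[C@](C)(CCC=C(C)C)Oc1ccc(O[Si](C(C)C)(C(C)C)C(C)C)cc1C
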